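**Plan**
1. The retrosynthesis first cuts the two C–C bonds of the CH2 bridge between ring A and ring B, giving aspidinol (ring A), acetylfilicinic acid (ring B) and a one-carbon unit.
2. Ring A is numbered around the ring as carbon 1 (butanoyl), carbon 2 (OH), carbon 3 (CH3), carbon 4 (OCH3), carbon 5 (bridge CH2) and carbon 6 (OH), and it is cut at the bond between carbon 1 and carbon 6. It is the carbocyclic isomer of 4-methoxy-5-methyl-6-(2-oxopentyl)-2-pyrone: the pyrone ring oxygen becomes the hydroxyl on carbon 2, the lactone carbonyl becomes carbon 6, and the side-chain CH2 and ketone become carbon 1 and the butanoyl C=O.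
3. The pyrone is cut at the side-chain CH2–CO bond, the O–CH3 bond, the lactone C–O bond and the C4–C5 bond of methyl 4-methyl-3,5-dioxohexanoate. Ring B is cut at its two C–CH3 bonds back to 2',4',6'-trihydroxyacetophenone.
4. Forward order: diketo ester, pyrone ring, methyl ether, side chain, ring A by recyclisation, aminomethyl group on carbon 5 of ring A, then union with the separately made ring B through the CH2 bridge.
5. The target has no stereocentre. The only geometric element in play, the cis relation of ester carbon and chain on the enol ether double bond of the ring-opened intermediate, is inherited from the pyrone ring.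

Key step: step 5

Assumption: ring B is drawn as one enol tautomer of a freely equilibrating β-triketone, so only regiochemistry has to be controlled.

**Route**

Step 1
Reactants: 1 methyl 3-oxopentanoate; 2 N-methoxy-N-methylacetamide
Product: 3 methyl 4-methyl-3,5-dioxohexanoate (racemic at C4, enolisable)
Conditions: LiN(iPr)2 (2.2 equiv), THF, 0 °C; then 2, −78 → 0 °C; aq HCl
Reagents that add atoms: none
Why: The β-keto ester dianion reacts at its γ-carbon (C4) and the N-methoxy-N-methylamide holds the adduct as a lithium chelate until work-up, so the Claisen-type γ-acylation should stop at the ketone.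

Step 2
Reactants: 3 methyl 4-methyl-3,5-dioxohexanoate
Product: 4 4-hydroxy-5,6-dimethyl-2H-pyran-2-one
Conditions: DBU (1.5 equiv), toluene, reflux; then aq HCl
Reagents that add atoms: none
Why: The enolate oxygen of the C5 ketone attacks the ester and methanol is lost, the usual base-promoted lactonisation of a 3,5-dioxo ester to the conjugated 4-hydroxy-2-pyrone.

Step 3
Reactants: 4 4-hydroxy-5,6-dimethyl-2H-pyran-2-one
Product: 5 4-methoxy-5,6-dimethyl-2H-pyran-2-one
Conditions: (CH3O)2SO2 (1.2 equiv), K2CO3, acetone, reflux
Reagents that add atoms: dimethyl sulfate, COS(=O)(=O)OC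
Why: Williamson-type O-methylation of the vinylogous acid under K2CO3 in acetone should give the 4-methoxy-2-pyrone rather than the 2-methoxy-4-pyranone isomer, and it places the future methyl ether of ring A carbon 4 on the only oxygen that can carry it.

Step 4
Reactants: 5 4-methoxy-5,6-dimethyl-2H-pyran-2-one; 6 N-methoxy-N-methylbutanamide
Product: 7 4-methoxy-5-methyl-6-(2-oxopentyl)-2H-pyran-2-one
Conditions: LiN(iPr)2 (1.1 equiv), THF, −78 °C; then 6, −78 → −20 °C; cold aq HCl
Reagents that add atoms: none
Why: Only the 6-methyl group gives an anion conjugated through the ring to the lactone carbonyl (the 5-methyl is cross-conjugated), and this vinylogous enolate should be C-acylated by the N-methoxy-N-methylamide, whose chelated adduct prevents both over-addition and quenching by the acidic product.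

Step 5
Reactants: 7 4-methoxy-5-methyl-6-(2-oxopentyl)-2H-pyran-2-one
Product: 9 1-(2,6-dihydroxy-4-methoxy-3-methylphenyl)butan-1-one (aspidinol), via ring-opened methyl ester 8 (not isolated)
Conditions: Mg(OCH3)2 (4 equiv), CH3OH, reflux; then cold aq HCl
Reagents that add atoms: magnesium dimethoxide, CO[Mg]OC (its methoxide is the ester OCH3 of intermediate 8 and is expelled again on ring closure; no atom of it stays in 9)
Why: Methoxide adds to the lactone carbonyl and the ring opens to ester 8, in which the magnesium ion chelates the 5,7-diketone; C6 of 8, the carbon between the two ketones, then attacks the ester carbonyl, methoxide leaves and the resulting 2-acylcyclohexene-1,3-dione enolises to the benzene ring, so the new bond joins carbon 1 and carbon 6 of ring A. The closest known reaction type is the Mg(OCH3)2-promoted Claisen (Dieckmann-type) recyclisation of 4-methoxy-6-(2-oxoalkyl)-2-pyrones to 2,6-dihydroxy-4-methoxyphenyl ketones. Ring A closes in the 6-exo-trig mode, the attacked C=O bond lying outside the ring being formed. No stereocentre is created, and the C4 centre of 8 disappears on aromatisation. The step needs Claisen closure to win over aldol closure and over reclosure to the pyrone, and it needs the methyl ether to end on carbon 4 of ring A. The enol ether makes C2 of 8 a vinylic CH that cannot serve as the enolate for an aldol attack on the C7 ketone and keeps ester carbon and C4 cis, the chelated diketone is the only carbon nucleophile, the aromatic product bound to magnesium is the thermodynamic sink, and the single methoxyl of the pyrone is carried unchanged to carbon 4 of ring A.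

Step 6
Reactants: 9 1-(2,6-dihydroxy-4-methoxy-3-methylphenyl)butan-1-one
Product: 10 1-{3-[(dimethylamino)methyl]-2,6-dihydroxy-4-methoxy-5-methylphenyl}butan-1-one
Conditions: CH2[N(CH3)2]2 (1.2 equiv), 1,4-dioxane, 60 °C; evaporation
Reagents that add atoms: bis(dimethylamino)methane, CN(C)CN(C)C
Why: In this phenol Mannich reaction the acidic phenol activates the aminal, which should transfer its dimethylaminomethyl group to carbon 5 of ring A, the only unsubstituted and doubly oxygen-activated ring carbon.

Step 7
Reactants: 11 2',4',6'-trihydroxyacetophenone (dried)
Product: 12 2-acetyl-3,5-dihydroxy-4,4-dimethylcyclohexa-2,5-dien-1-one (acetylfilicinic acid)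
Conditions: NaOCH3 (3 equiv), CH3I (2.2 equiv), CH3OH, 0 °C → rt; then aq HCl
Reagents that add atoms: iodomethane, CI
Why: The phloroglucinol polyanion is C-methylated by SN2 attack on CH3I, and the once-methylated carbon should be methylated again to the gem-dimethyl cyclohexadienone, which can no longer rearomatise (dearomatising double C-alkylation, the standard entry to acylfilicinic acids).

Step 8
Reactants: 10 1-{3-[(dimethylamino)methyl]-2,6-dihydroxy-4-methoxy-5-methylphenyl}butan-1-one; 12 2-acetyl-3,5-dihydroxy-4,4-dimethylcyclohexa-2,5-dien-1-one
Product: 14 2-acetyl-6-[(3-butanoyl-2,4-dihydroxy-6-methoxy-5-methylphenyl)methyl]-3,5-dihydroxy-4,4-dimethylcyclohexa-2,5-dien-1-one, via ortho-quinone methide 13 (not isolated)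
Conditions: 10 and 12 (1:1), 1,4-dioxane, 90 °C, N2 stream; then dilute aq HCl wash
Reagents that add atoms: none
Why: The acidic triketone 12 protonates the amine of 10, dimethylamine is lost to give quinone methide 13, and the enolate of 12 adds through its only unsubstituted ring carbon, which becomes the bridge-bearing carbon of ring B (elimination then Michael addition, the aminomethylphenol acting as a quinone methide precursor); 10 has no free ring carbon, so the mixed dimer should be favoured.

**Compound list**
1 | methyl 3-oxopentanoate | CCC(=O)CC(=O)OC | starting material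
2 | N-methoxy-N-methylacetamide | CC(=O)N(C)OC | starting material
3 | methyl 4-methyl-3,5-dioxohexanoate (racemic at C4) | CC(=O)C(C)C(=O)CC(=O)OC | intermediate
4 | 4-hydroxy-5,6-dimethyl-2H-pyran-2-one | CC1=C(C)C(O)=CC(=O)O1 | intermediate
5 | 4-methoxy-5,6-dimethyl-2H-pyran-2-one | CC1=C(C)C(OC)=CC(=O)O1 | intermediate
6 | N-methoxy-N-methylbutanamide | CCCC(=O)N(C)OC | starting material
7 | 4-methoxy-5-methyl-6-(2-oxopentyl)-2H-pyran-2-one | CCCC(=O)CC1=C(C)C(OC)=CC(=O)O1 | intermediate
8 | methyl (2E)-3-methoxy-4-methyl-5,7-dioxodec-2-enoate (ester carbon and C4 cis; racemic at C4; formed in the flask as its magnesium chelate, not isolated) | CCCC(=O)CC(=O)C(C)/C(OC)=C\C(=O)OC | intermediate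
9 | 1-(2,6-dihydroxy-4-methoxy-3-methylphenyl)butan-1-one (aspidinol) | CCCC(=O)c1c(O)c(C)c(OC)cc1O | intermediate
10 | 1-{3-[(dimethylamino)methyl]-2,6-dihydroxy-4-methoxy-5-methylphenyl}butan-1-one | CCCC(=O)c1c(O)c(C)c(OC)c(CN(C)C)c1O | intermediate
11 | 2',4',6'-trihydroxyacetophenone | CC(=O)c1c(O)cc(O)cc1O | starting material
12 | 2-acetyl-3,5-dihydroxy-4,4-dimethylcyclohexa-2,5-dien-1-one (acetylfilicinic acid) | CC(=O)C1=C(O)C(C)(C)C(O)=CC1=O | intermediate
13 | 2-butanoyl-3-hydroxy-5-methoxy-4-methyl-6-methylidenecyclohexa-2,4-dien-1-one (formed in the flask, not isolated) | CCCC(=O)C1=C(O)C(C)=C(OC)C(=C)C1=O | intermediate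
14 | 2-acetyl-6-[(3-butanoyl-2,4-dihydroxy-6-methoxy-5-methylphenyl)methyl]-3,5-dihydroxy-4,4-dimethylcyclohexa-2,5-dien-1-one | CCCC(=O)c1c(O)c(C)c(OC)c(CC2=C(O)C(C)(C)C(O)=C(C(C)=O)C2=O)c1O | target

**Step count**
Total: 8 steps. Longest linear sequence: 7 steps (steps 1 to 6 and step 8, from 1 to 14); step 7 is a one-step side branch.

**Steps most likely to fail**

Step 5. Mg(OCH3)2 may first deprotonate the side-chain CH2 of 7, and the extended enolate would then make the lactone carbonyl too electron-rich for methoxide to open the ring. Alternatively the open ester may reclose to the pyrone faster than the carbon–carbon closure next to the 5-methyl group. The fallback leaves the route at 3 and rejoins it at 9. Compound 3 would be converted with LiN(iPr)2 (3.3 equiv) in THF into its trianion and acylated at the terminal carbon with 6 to give methyl 4-methyl-3,5,7-trioxodecanoate F1. This open-chain triketo ester would be closed in the Claisen mode with KOH in aqueous methanol to 1-(2,4,6-trihydroxy-3-methylphenyl)butan-1-one F2. The hydroxyl para to the ketone, the most acidic one and the only one that cannot hydrogen-bond to the carbonyl, would then be methylated with (CH3O)2SO2 (1 equiv) and K2CO3 in acetone to give 9. The price is that Claisen against aldol selectivity and the position of the methyl ether are no longer fixed by an enol ether.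

Step 8. Loss of dimethylamine from the phenolic aminomethyl compound may be slow at temperatures where methylene bridges between phloroglucinol units already exchange by retro-Michael cleavage, so symmetrical dimers would build up at the cost of the mixed one. The fallback sets out from 9 and 12, bypasses 10 and returns at 14. Both partners would be dissolved in dilute aqueous KOH at 0 °C and treated with one equivalent of aqueous formaldehyde. The more acidic 12 should be hydroxymethylated first to 2-acetyl-3,5-dihydroxy-6-(hydroxymethyl)-4,4-dimethylcyclohexa-2,5-dien-1-one F3, which loses water to the methylidene trione and is captured at carbon 5 of ring A by the phenoxide of 9 (hydroxymethylation followed by Michael addition). The mixed dimer 14 would be separated from the two symmetrical dimers by chromatography.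

Step 4. Proton transfer from the α-CH2 of the amide to the lithiated pyrone, or slow addition to the amide, may return 5 unchanged. The fallback sets out from 5 and returns at 7. The same lithiated pyrone would be added to butanal at −78 °C, an aldol addition that is faster than proton transfer, to give racemic 6-(2-hydroxypentyl)-4-methoxy-5-methyl-2H-pyran-2-one F4. The secondary alcohol would then be converted into 7 by Dess–Martin oxidation in CH2Cl2 at room temperature.

**Further compounds**
F1 | step 5 | methyl 4-methyl-3,5,7-trioxodecanoate (racemic at C4) | CCCC(=O)CC(=O)C(C)C(=O)CC(=O)OC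
F2 | step 5 | 1-(2,4,6-trihydroxy-3-methylphenyl)butan-1-one | CCCC(=O)c1c(O)c(C)c(O)cc1O
F3 | step 8 | 2-acetyl-3,5-dihydroxy-6-(hydroxymethyl)-4,4-dimethylcyclohexa-2,5-dien-1-one | CC(=O)C1=C(O)C(C)(C)C(O)=C(CO)C1=O
F4 | step 4 | 6-(2-hydroxypentyl)-4-methoxy-5-methyl-2H-pyran-2-one (racemic) | CCCC(O)CC1=C(C)C(OC)=CC(=O)O1
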